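At late times in this flask I reckon with one difference. Each substrate consumed takes one partner, so once the solid reagent has dissolved, c_partner stands above c_substrate by the excess of solid reagent charged over substrate charged, substrate being the limiting reagent: 0.0400 M. With the proposed step, ln(c_partner/c_substrate) then rises on a straight line, with a slope proportional to catalyst and to the excess.

| setting | spring | autumn | flask |
|---|---|---|---|
| substrate | 0.80 M | 0.80 M | 0.80 M |
| solid reagent | 0.84 M | 1.3 M | 0.840 M |
| catalyst | 80 mM | 80 mM | 80 mM |
| remark | the very flask that is asked about, followed so far | run made earlier |  |
| time |  |  | 8.0 min |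

| run | time / min | product / % | substrate / % |
|---|---|---|---|
| spring | 0.200 | 7.3 | 93.0 |
| spring | 0.667 | 35.5 | 64.6 |
| spring | 1.00 | 50.0 | 49.6 |
| spring | 2.00 | 71.3 | 28.2 |
| spring | 2.50 | 77.0 | 22.4 |
| spring | 3.00 | 80.7 | 19.2 |
| autumn | 0.417 | 20.5 | 79.0 |
| autumn | 0.667 | 35.4 | 64.2 |
| autumn | 1.33 | 64.9 | 35.5 |
| autumn | 2.00 | 81.5 | 18.9 |
| autumn | 3.00 | 92.9 | 7.1 |
| autumn | 6.00 | 99.7 | 0.8 |

(scatter of a reading: 0.3 percentage points)

- solid reagent is a solid; its amount is given per volume of the solution
- steps that have been proposed: substrate + partner + catalyst -> catalyst + product; solid reagent <-> partner
- at the start none of the solid reagent is in solution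

- teal: doubling the amount of catalyst, all else as stated
- ochre: doubling the solubility of the solid reagent, all else as stated
- green: doubling the dissolution coefficient of the solid reagent, all else as stated

1. amount of product at 8.0 min, in percent of the substrate charged
2. the change that raises the amount of product at 8.0 min, in percent of the substrate charged most ("none" if none brings more than 2 percentage points) (teal / ochre / green / none)
3. amount of product at 8.0 min, in percent of the substrate charged, after ochre

I assume the tail has begun by 2.00 min. The substrate readings of the spring run give a log ratio of 0.163 there and 0.231 at 3.00 min, so the slope reads 0.0682 min⁻¹. Carried to 8.0 min, the ratio's logarithm is 0.573, which gives 93.5% product. Doubling the catalyst doubles the slope, so as a rough estimate I take twice that logarithm and get 97.7%, a gain of 4.2 percentage points. Ochre and green act on the dissolving, so I try them as an earlier start of the tail: a full minute earlier gives 94.4%, a gain of 0.9 points, less than the margin of 2 points.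

The weak link is a slope from two close readings. If the tail has begun by 1.00 min, where the log ratio is 0.0960, the wider span, which keeps the same last reading, gives 0.0677 min⁻¹ and 93.5%.

The forecast says 93.6%, teal and 94% after ochre, on the ground “Faster or greater dissolution only brings exhaustion forward”; my one-minute trial, at 94.4%, stands higher than its ochre figure.

The flask gives 93.5%; teal adds 4 points, ochre 0.2 points, green 0.12 points, and ochre stands at 93.6%.

    substrate + partner + catalyst → catalyst + product (k = 0.350 M⁻² s⁻¹)
    solid reagent ⇌ partner, rate k2*(cs2 - [partner]) while solid is left; crystals form when [partner] > cs2 (solubility = 0.610 M, k = 0.0910 s⁻¹)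

The forecast's 93.6% belongs to this charge: at 1.01 M of solid reagent the answer has moved by 5 points. With 2.0 M of substrate the difference reverses, substrate now standing above solid reagent by 1.16 M, which is 58.0% of that charge, and that neighbour holds 58.0% substrate at 8.00 min. This flask is not at rest at 8.00 min: it still holds 6.55% substrate and 0.0924 M partner. At 80.0 min substrate in this flask is down to 0.0226%, product is >99.9%, and partner stands at 0.0402 M, about equal to the excess of 0.0400 M.

The earlier runs and the new flask come from a simulation from invented constants, noise included.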